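The new flask charges nucleophile to electrophile at 0.950, the north run at 0.480.

| flask | electrophile | nucleophile | solid base | remark | time |
|---|---|---|---|---|---|
| north | 0.050 M | 0.024 M (fed, over 1.0 h) | 0.050 M | run made earlier |  |
| flask | 0.050 M | 0.0475 M (fed, over 1.0 h) | 0.0500 M |  | 10 h |

north run (percent of the electrophile charged)

| time / min | electrophile / % | target / % |
|---|---|---|
| 5.00 | 87 | 3 |
| 8.00 | 79 | 0 |
| 12.0 | 66 | 2 |
| 15.0 | 65 | 0 |
| 25.0 | 52 | 4 |
| 40.0 | 36 | 3 |
| 60.0 | 24 | 5 |

(each reading ± 2 percentage points)

- percent here means electrophile units held: one side product counts as two
- solid base is a solid; its amount is given per volume of the solution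
- steps thought possible: electrophile + nucleophile -> acid set free + target; nucleophile + acid set free <-> protonated nucleophile; acid set free + free base <-> salt of the base; solid base <-> free base; electrophile <-> dormant form; electrophile + target -> side product
- at the start none of the solid base is in solution
- what has gone from electrophile into another species counts as reacted, even if it can come back
- the earlier runs do not show how much of nucleophile is bound; that part of a forecast is a guess

- part of the electrophile that has reacted at 10 h
- share of the unused nucleophile that is free and not bound as protonated nucleophile, at 10 h

In the north run, the specific rate of the electrophile, its fractional loss per minute, starts at 0.0279 min⁻¹ over the first 5.00 min. From 25.0 min to 60.0 min it reads 0.0221 min⁻¹, lower, although the nucleophile fed grows from 0.00200 M to 0.024 M. So this reckoning takes the early fall as the step into the dormant form, which runs back.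

That is the first slowing: once balanced, the electrophile is a steady share of the pool it forms with the dormant form. As a guess, this reckoning takes for that share the 24% read at 60.0 min, a scattered reading of the charge that was still falling. The second term is the nucleophile route of the north run. As a guess, that route took up twice the 5% of target read at 60.0 min, with electrophile taken near half its charge over the hour, which gives 0.00333 min⁻¹ at a mean nucleophile of 0.0120 M. For the new flask, this reckoning lets one nucleophile take two electrophile, so the whole electrophile charge leaves about 0.0225 M of nucleophile unused, a factor 1.88 on that mean.

The drain rate, the pseudo-first-order rate at which the balanced pool of electrophile and dormant form falls, is the product of share, route and factor: 0.0900 h⁻¹. Joining the ends, this reckoning lets the new flask balance within 1.0 h and then drain for 9.00 h, so it gives 89.3% reacted. It gives no figure for the free share, which the north run does not show.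

The forecast says 99.5% and 88%, above this reckoning on the first. Its ground: “nine more hours should drain electrophile and the dormant pool”.

The new flask gives 93.7% and 51.1%.

    electrophile + nucleophile → acid set free + target (k = 0.290 M⁻¹ min⁻¹)
    nucleophile + acid set free ⇌ protonated nucleophile, settled at all times (K = 5100 M⁻¹)
    acid set free + free base ⇌ salt of the base (K = 23000 M⁻¹, k = 3.00 M⁻¹ min⁻¹)
    solid base ⇌ free base, rate k4*(cs4 - [free base]) while solid is left; crystals form when [free base] > cs4 (solubility = 42.0 mM, k = 0.510 min⁻¹)
    electrophile ⇌ dormant form (K = 2.90, k = 0.0330 min⁻¹)
    electrophile + target → side product (k = 0.450 M⁻¹ min⁻¹)

At 10.0 h the new flask holds 6.33% electrophile beside 21.8% dormant form, which counts as reacted. Over the second half of the time, the electrophile of the new flask falls on average at 0.108 h⁻¹, against the drain rate of 0.0900 h⁻¹. For the neighbour with 0.020 M of electrophile, the same drain rate reckons to 0.150 h⁻¹ and 93.8% reacted. That neighbour gives 95.5%.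

(Readings and results were generated by integration on assumed constants; the scatter is artificial.)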